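## The problem

Target 26 joins three ring units through two adjacent fully substituted carbons. The labels used throughout are: ring A, the methoxy-enedione ring; ring B, the cyclopentane; Ca, the carbon shared by rings A and B; Cb, the ring-B CH that carries isopropyl; Cc and Cd, the two ring-B CH2 groups (Cd is bonded to Ce); Ce, pinane C2, shared by ring B and the pinane. Ring B therefore has to be built around a quaternary–quaternary Ca–Ce bond that is flanked by the branched centre Cb. Of the five stereocentres, the two pinane bridgeheads come with the terpene and can control Ce, because reagents reach pinane C2 from the face away from the CMe2 bridge. Cb can be tied to Ca through a cyclic transition state, but Ca is stereogenic only because the two carbonyl arms of ring A differ at a distance (CMe2 on one side, C(Me)=C(OMe) on the other), and this is the hardest centre to control. The molecule tolerates little: the pinane cyclobutane opens through a cation or radical at C2, the vinylogous methyl ester hydrolyses in aqueous acid, the non-enolisable 1,3-diketone at Ca can suffer retro-Claisen cleavage by alkoxide or hydroxide, and any open-chain precursor with a carbonyl two carbons from Cb can expel the ring-A enolate by retro-Michael reaction. Ring A adds a regiochemical question, since three ring oxygens could carry the methyl group. The feature that allows a short ring-B closure is that Ce and pinane C3 can be the two carbons of a pinene C2=C3 alkene: a carbene carbon Cd held on Ca through Cb and Cc can add to its open face, and of the three cyclopropane bonds so formed only the extra Cd–C3 bond joins two CH carbons, so hydrogenolysis can remove it again.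

## Retrosynthesis

26 is traced back to cyclopropane 25, which differs only by an extra Cd–C3 bond. No skeletal bond of the target is cut; the gain is that the Cd–Ce bond to a quaternary carbon becomes the product of an addition to an alkene. The forward step must cleave the one cyclopropane bond between two CH carbons and leave ring A alone.

25 is disconnected at Cd–Ce and Cd–C3 to tosylhydrazone 22, through 1-pyrazoline 24 and diazoalkane 23. Closing ring B at Ca–Cb or Ca–Ce instead would require an ionic ring closure that creates a quaternary centre next to another one. A diazoalkane or carbene at Cd tolerates that congestion and takes its facial bias from the pinene. Two rings, two bonds and three stereocentres are removed. The forward reaction needs addition on the face anti to the CMe2 bridge, preference for the alkene over the ring-A carbonyls, and aprotic base.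

22 comes from aldehyde 20 and hydrazide 21, 20 from alcohol 19, and 19 from vinyl compound 17 by hydroboration (through borane 18). No skeletal bond is cut. The terminal alkene is chosen as the aldehyde precursor because it is what a sigmatropic Ca–Cb bond formation delivers, and it is inert until needed. The forward steps must spare the pinene alkene and avoid base once the aldehyde is present.

17 is cut at Ca–Cb to allyl dienyl ether 16 (Claisen rearrangement). The neighbouring cut, a Michael addition of 13 to enal 14, would form the most congested bond reversibly and offers no handle on Ca, because the two enolate oxygens are alike. In 16 the arms differ (ether against carbonyl), the bond forms irreversibly, and a chair transition state ties Cb to Ca. 16 has no stereocentre outside the pinene. The forward reaction needs the chair geometry, passage of the allyl unit on the open side of the pinene, and a temperature below the onset of a following Cope rearrangement.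

16 is cut at the allyl C–O bond to vinylogous acid 13 and allylic alcohol 15 (from enal 14). The forward O-alkylation must occur at the oxygen on the carbon next to CMe2, because this choice is what later decides Ca.

13 is cut at Ca–Ce to dione 12 and enol triflate 4. Forming this bond before Ca is quaternary makes it an ordinary enolate alkenylation; forming it after the Cb side chain is in place would require a reductive elimination to a quaternary carbon.

12 is traced through acid 11, ester 10, the aromatic C-methyl intermediates 9 and 8, and methyl ether 7 to benzyl ester 6 and acid 5. The cuts are three C–CH3 bonds, one O–CH3 bond and the ester. Because 7 and 9 are symmetric, only one constitution of 10 can arise, so the position of the methoxy group is fixed by symmetry. The ester blocks Ca during methylation and is removed without acid or base. Direct enol-ether formation on an unsymmetrical trimethyl trione with a free ring CH2 was set aside, because the least hindered oxygens flank that CH2.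

4 comes from nopinone 3 by enol triflation, and 3 from (+)-β-pinene 1 by ozonolysis (through ozonide 2). Both bridgehead stereocentres are carried through unchanged.

## Roads not taken

Alternative 1: The cut is the Ca–Cb bond, made by an oxidative radical cyclisation. Mn(OAc)3 in acetic acid would oxidise malonate A1, in which Ce is already a quaternary pinane carbon carrying a 4-methylpent-3-enyl chain, to the Ca radical. 5-exo closure onto the trisubstituted alkene, oxidation to the tertiary cation and capture by the cis ester would give lactone ester A2.
- Merits: the congested Ca–Cb bond forms irreversibly, and the cis-fused lactone records the Ca/Cb relationship. The two acyl groups on Ca are chemically different from the start (lactone carbonyl and ester), so Ca could be defined with less ambiguity than through the rearrangement of 16; in this respect the road is better.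
- Weak points: Ce must first be made as a quaternary centre with the malonate syn to the CMe2 bridge, that is, by bond formation on the shielded face. The lactone oxygen sits on the future isopropyl carbon and must be removed. All of ring A must still be annulated onto two carboxyl carbons and O-methylated regioselectively after the key step.
- Comparison: the chosen plan offsets its less direct control of Ca with a ring A that arrives complete and regiochemically fixed in 12, and with a Ce that is created by addition to the open alkene face.

Alternative 2: The cuts are Cb–Cc and Ca–Ce, a formal [3+2] assembly of ring B. Base would add the nitronate of the pinene-based nitroalkane carbonate A4 to isobutylidene dione A3. Pd(PPh3)4 would then ionise the allylic carbonate, and the ring-A enolate would attack pinane C2 to give nitro spirocycle A5. Denitration and alkene hydrogenation would finish the synthesis.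
- Merits: this is the most convergent and shortest road. Ring A and the pinane are used intact and both ring-B bonds form in one flask; in step count it is clearly better than the chosen plan.
- Weak points: the enolate must attack the more substituted allyl terminus to make a quaternary carbon next to quaternary Ca, and it must do so on the face syn to the CMe2 bridge. Zerovalent palladium would have to sit on the open face and the nucleophile enter from the shielded one; attack at C4 is the expected course. Ca, Cb and Ce form with no element that relates Cb to the pinene, and A3 is a reactive heterodiene.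
- Comparison: the chosen plan is longer, but each stereocentre has its own control element and Ce is made with, not against, the facial bias of the pinene.

Alternative 3: Ring A is built last, cutting a Ca–acyl bond and the bond closed by Dieckmann condensation. The lithium enolate of ring-B ester A6 would be C-acylated at Ca by acid chloride A7, and excess base would close ring A onto the methyl ester to give triketone A8, which is O-methylated last.
- Merits: ring A, with its vinylogous ester and cleavable 1,3-diketone, would not have to survive the ring-B chemistry. The two carbonyl arms on Ca differ by origin, so Ca is set in one facially selective acylation. In both respects this road is better than the chosen one.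
- Weak points: A6 still contains the whole Ca–Ce–Cb problem, so ring B must be made without help from ring A. C-acylation of an ester enolate flanked by quaternary Ce and CH(iPr) competes with O-acylation. The final O-methylation must choose between two hindered oxygens with no symmetry to help.
- Comparison: the chosen plan fixes the ring-A regiochemistry by symmetry at the stage of 7 to 10 and forms Ca–Cb by an intramolecular rearrangement instead of an intermolecular acylation at a neopentyl-type carbon.

Key step: step 14

Remark: salts formed by deprotonation (enolates, phenoxides, the tosylhydrazone anion) are treated as the same compound as their conjugate acids and carry no number of their own; enolisable compounds are drawn as one tautomer.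

## Route

Step 1
Reactants: 1 (+)-β-pinene
Product: 3 (−)-nopinone [(1S,5R)-6,6-dimethylbicyclo[3.1.1]heptan-2-one], via secondary ozonide 2 (not isolated)
Conditions: O3, CH2Cl2, −78 °C; then Me2S, −78 °C → rt
Reagents that add atoms: ozone, [O-][O+]=O
Why: Ozonolysis of the 1,1-disubstituted alkene with reductive work-up; the bicyclic skeleton and both bridgehead stereocentres are untouched, so 3 keeps the configuration of 1.

Step 2
Reactants: 3 (−)-nopinone
Product: 4 (1S,5R)-6,6-dimethylbicyclo[3.1.1]hept-2-en-2-yl trifluoromethanesulfonate
Conditions: LiN(SiMe3)2, THF, −78 °C; PhNTf2, −78 → 0 °C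
Reagents that add atoms: N-phenylbis(trifluoromethanesulfonimide), O=S(=O)(N(c1ccccc1)S(=O)(=O)C(F)(F)F)C(F)(F)F
Why: Enolate O-sulfonylation (enol triflate formation); only C3 can be deprotonated because C1 is a bridgehead, so a single regioisomer forms.

Step 3
Reactants: 5 2,4,6-trihydroxybenzoic acid
Product: 6 benzyl 2,4,6-trihydroxybenzoate
Conditions: BnBr, KHCO3, DMF, rt
Reagents that add atoms: benzyl bromide, BrCc1ccccc1
Why: Carboxylate O-alkylation (SN2); bicarbonate ionises the acid but not the phenols, and the benzyl ester is chosen because it can later be removed under neutral conditions.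

Step 4
Reactants: 6 benzyl 2,4,6-trihydroxybenzoate
Product: 7 benzyl 2,6-dihydroxy-4-methoxybenzoate
Conditions: Me2SO4 (1.05 equiv), K2CO3, acetone, rt
Reagents that add atoms: dimethyl sulfate, COS(=O)(=O)OC
Why: Williamson ether synthesis; the 4-hydroxyl is the only one not hydrogen-bonded to the ester carbonyl and is the most acidic, so mono-methylation occurs there and the ring stays symmetric.

Step 5
Reactants: 7 benzyl 2,6-dihydroxy-4-methoxybenzoate
Product: 10 benzyl 2-hydroxy-4-methoxy-3,3,5-trimethyl-6-oxocyclohexa-1,4-diene-1-carboxylate, via mono-C-methyl benzoate 8 (not isolated), via di-C-methyl benzoate 9 (not isolated)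
Conditions: MeI (4 equiv), KOtBu (3.3 equiv), tBuOH–THF, 0 → 40 °C
Reagents that add atoms: iodomethane, CI
Why: Alkylative dearomatisation of a polyphenolate: C-methylation at C3 and C5, then a third methylation at one of these now equivalent carbons. The ester-bearing carbon is not alkylated, the enol ether blocks a fourth C-methylation, and the symmetry of 9 allows only one constitution of 10; tert-butoxide avoids ester exchange.

Step 6
Reactants: 10 benzyl 2-hydroxy-4-methoxy-3,3,5-trimethyl-6-oxocyclohexa-1,4-diene-1-carboxylate
Product: 12 5-methoxy-4,6,6-trimethylcyclohex-4-ene-1,3-dione, via β-keto acid 11 (not isolated)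
Conditions: H2 (1 atm), Pd/C, EtOAc, rt; then 40 °C
Reagents that add atoms: none
Why: Benzyl ester hydrogenolysis followed by spontaneous decarboxylation of the β-keto acid; the tetrasubstituted vinylogous-ester alkene is not reduced under these mild conditions.

Step 7
Reactants: 12 5-methoxy-4,6,6-trimethylcyclohex-4-ene-1,3-dione; 4 (1S,5R)-6,6-dimethylbicyclo[3.1.1]hept-2-en-2-yl trifluoromethanesulfonate
Product: 13 3-hydroxy-5-methoxy-4,4,6-trimethyl-2-[(1S,5R)-6,6-dimethylbicyclo[3.1.1]hept-2-en-2-yl]cyclohexa-2,5-dien-1-one (enol form of the 2-pinenyl dione)
Conditions: Pd2(dba)3 (2.5 mol %), XPhos (7.5 mol %), K3PO4, 1,4-dioxane, 90 °C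
Reagents that add atoms: none
Why: Palladium-catalysed α-alkenylation of a stabilised enolate with an alkenyl triflate (oxidative addition to zerovalent palladium, enolate binding, C–C reductive elimination assisted by the bulky biarylphosphine). Only the carbon between the two carbonyls is nucleophilic, and no stereocentre is created because 13 is enolised.

Step 8
Reactants: 14 (E)-4-methylpent-2-enal
Product: 15 (E)-4-methylpent-2-en-1-ol
Conditions: NaBH4, CeCl3·7H2O, MeOH, 0 °C
Reagents that add atoms: none
Why: Luche 1,2-reduction of the enal; the E geometry is retained.

Step 9
Reactants: 13 enol form of the 2-pinenyl dione; 15 (E)-4-methylpent-2-en-1-ol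
Product: 16 3-{[(2E)-4-methylpent-2-en-1-yl]oxy}-5-methoxy-4,4,6-trimethyl-2-[(1S,5R)-6,6-dimethylbicyclo[3.1.1]hept-2-en-2-yl]cyclohexa-2,5-dien-1-one (allyl ether on the oxygen next to CMe2)
Conditions: PPh3, DIAD, THF, 0 °C → rt
Reagents that add atoms: none
Why: Mitsunobu O-alkylation of a vinylogous acid (SN2 at the primary allylic carbon, E alkene retained). Reaction through the oxygen on the carbon next to CMe2 gives the cross-conjugated 3,5-dialkoxy dienone and avoids the in-plane methyl group beside the other oxygen.

Step 10
Reactants: 16 allyl dienyl ether
Product: 17 (2R)-5-methoxy-4,6,6-trimethyl-2-[(3S)-4-methylpent-1-en-3-yl]-2-[(1S,5R)-6,6-dimethylbicyclo[3.1.1]hept-2-en-2-yl]cyclohex-4-ene-1,3-dione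
Conditions: PhMe, 110 °C, sealed tube
Reagents that add atoms: none
Why: Claisen rearrangement ([3,3]-sigmatropic) through a chair transition state: the E alkene places isopropyl pseudo-equatorial, which fixes Cb relative to Ca. The allyl unit should travel over the ring-A face beside the vinylic C3–H of the pinene and past its CH2 bridge, not the CMe2 bridge, which fixes both centres relative to the terpene (Ca R, Cb S).

Step 11
Reactants: 17 Claisen product
Product: 19 (2R)-2-[(3R)-1-hydroxy-4-methylpentan-3-yl]-5-methoxy-4,6,6-trimethyl-2-[(1S,5R)-6,6-dimethylbicyclo[3.1.1]hept-2-en-2-yl]cyclohex-4-ene-1,3-dione, via B-alkyl-9-BBN adduct 18 (not isolated)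
Conditions: 9-BBN (1.5 equiv), THF, 0 °C → rt; then NaBO3·4H2O, H2O, rt
Reagents that add atoms: sodium perborate, [Na+].[Na+].O[B-]1(O)OO[B-](O)(O)OO1 (oxygen of the alcohol); 9-BBN, B1C2CCCC1CCC2 (its boron and carbons remain only in 18)
Why: Anti-Markovnikov hydroboration–oxidation; 9-BBN should react with the monosubstituted alkene far faster than with the hindered pinene alkene or the hindered ketones. Perborate avoids strongly basic peroxide, which could cleave the non-enolisable 1,3-diketone; Ca and Cb are not touched.

Step 12
Reactants: 19 primary alcohol
Product: 20 (3R)-3-{(1R)-4-methoxy-3,5,5-trimethyl-2,6-dioxo-1-[(1S,5R)-6,6-dimethylbicyclo[3.1.1]hept-2-en-2-yl]cyclohex-3-en-1-yl}-4-methylpentanal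
Conditions: DMP, CH2Cl2, 0 °C → rt
Reagents that add atoms: none
Why: Dess–Martin oxidation of the primary alcohol to the aldehyde under non-basic conditions, so retro-Michael loss of the ring-A enolate from 20 is avoided.

Step 13
Reactants: 20 aldehyde; 21 p-toluenesulfonyl hydrazide
Product: 22 p-toluenesulfonylhydrazone of 20 (C=N geometry not defined and not relevant)
Conditions: MeOH, rt
Reagents that add atoms: none
Why: Hydrazone formation at the aldehyde; the two ring ketones do not compete because one is a vinylogous ester and the other lies between two quaternary carbons.

Step 14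
Reactants: 22 tosylhydrazone
Product: 25 cyclopropane (26 with an additional Cd–C3 bond, three-membered ring Cd–Ce–C3 on the pinane face anti to the CMe2 bridge), via diazoalkane 23 (not isolated), via 1-pyrazoline 24 (not isolated)
Conditions: K2CO3 (1.5 equiv), 1,4-dioxane, 110 °C, dark; then hν (350 nm), 20 °C
Reagents that add atoms: none
Why: Carbonate forms the hydrazone anion, which loses p-toluenesulfinate on heating (Bamford–Stevens) to give diazoalkane 23; this adds as a 1,3-dipole across the tethered C2=C3 alkene to give 1-pyrazoline 24, and irradiation expels N2 to leave the cyclopropane. The closest known reaction type is the intramolecular diazoalkane–alkene cycloaddition of hex-5-enal tosylhydrazone salts followed by photochemical or thermal nitrogen extrusion to bicyclo[3.1.0]hexanes. Ring B closes in the 5-exo sense (Cd bonds to the proximal alkene carbon Ce through a three-atom tether, helped by quaternary Ca), the pyrazoline ring forms in the same [3+2] event, and the three-membered ring closes by collapse of the 1,3-diradical or concerted loss of N2. Ce is set by facial selectivity: both new bonds form on the alkene face away from the CMe2 bridge, whose syn methyl shields the other face, so Cd ends up anti and Ca syn to that bridge; Cd and C3 follow because the addition is suprafacial and the ring fusion must be cis. Ca and Cb are spectators, and isopropyl ends up on the side of the small C3 arm, not of the bridgehead, so the substrate and the alkene bias should reinforce each other. The step needs the diazoalkane to choose the alkene over the two ring-A carbonyls, which their vinylogous-ester character and their position between quaternary carbons should secure; aprotic carbonate conditions keep the diazoalkane from protonation and the hydrazone from base-induced retro-Michael cleavage. Alkene formation from the diradical is blocked because its central carbon Ce carries no hydrogen.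

Step 15
Reactants: 25 cyclopropane
Product: 26 target
Conditions: H2 (3 atm), PtO2, AcOH, rt
Reagents that add atoms: none
Why: Heterogeneous hydrogenolysis of a cyclopropane; platinum cleaves the least substituted and most exposed bond, here Cd–C3 between the two CH carbons on the face away from the CMe2 bridge. Both bonds to quaternary Ce and its configuration are kept, and the hindered ketone and the tetrasubstituted vinylogous ester should survive.

## Compound list

1 | (+)-β-pinene, (1R,5R)-6,6-dimethyl-2-methylidenebicyclo[3.1.1]heptane | C=C1CC[C@@H]2C[C@H]1C2(C)C | starting material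
2 | secondary ozonide of 1 (1,2,4-trioxolane spiro-fused at pinane C2, either configuration at the spiro carbon) | C1OC2(OO1)CC[C@@H]1C[C@H]2C1(C)C | intermediate
3 | (−)-nopinone, (1S,5R)-6,6-dimethylbicyclo[3.1.1]heptan-2-one | O=C1CC[C@@H]2C[C@H]1C2(C)C | intermediate
4 | (1S,5R)-6,6-dimethylbicyclo[3.1.1]hept-2-en-2-yl trifluoromethanesulfonate | O=S(=O)(OC1=CC[C@@H]2C[C@H]1C2(C)C)C(F)(F)F | intermediate
5 | 2,4,6-trihydroxybenzoic acid | OC(=O)c1c(O)cc(O)cc1O | starting material
6 | benzyl 2,4,6-trihydroxybenzoate | O=C(OCc1ccccc1)c1c(O)cc(O)cc1O | intermediate
7 | benzyl 2,6-dihydroxy-4-methoxybenzoate | COc1cc(O)c(C(=O)OCc2ccccc2)c(O)c1 | intermediate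
8 | benzyl 2,6-dihydroxy-4-methoxy-3-methylbenzoate | COc1cc(O)c(C(=O)OCc2ccccc2)c(O)c1C | intermediate
9 | benzyl 2,6-dihydroxy-4-methoxy-3,5-dimethylbenzoate | COc1c(C)c(O)c(C(=O)OCc2ccccc2)c(O)c1C | intermediate
10 | benzyl 2-hydroxy-4-methoxy-3,3,5-trimethyl-6-oxocyclohexa-1,4-diene-1-carboxylate | COC1=C(C)C(=O)C(C(=O)OCc2ccccc2)=C(O)C1(C)C | intermediate
11 | 2-hydroxy-4-methoxy-3,3,5-trimethyl-6-oxocyclohexa-1,4-diene-1-carboxylic acid | COC1=C(C)C(=O)C(C(=O)O)=C(O)C1(C)C | intermediate
12 | 5-methoxy-4,6,6-trimethylcyclohex-4-ene-1,3-dione (drawn as the dione) | COC1=C(C)C(=O)CC(=O)C1(C)C | intermediate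
13 | 3-hydroxy-5-methoxy-4,4,6-trimethyl-2-[(1S,5R)-6,6-dimethylbicyclo[3.1.1]hept-2-en-2-yl]cyclohexa-2,5-dien-1-one | COC1=C(C)C(=O)C(=C(O)C1(C)C)C1=CC[C@@H]2C[C@H]1C2(C)C | intermediate
14 | (E)-4-methylpent-2-enal | CC(C)/C=C/C=O | starting material
15 | (E)-4-methylpent-2-en-1-ol | CC(C)/C=C/CO | intermediate
16 | 3-{[(2E)-4-methylpent-2-en-1-yl]oxy}-5-methoxy-4,4,6-trimethyl-2-[(1S,5R)-6,6-dimethylbicyclo[3.1.1]hept-2-en-2-yl]cyclohexa-2,5-dien-1-one | COC1=C(C)C(=O)C(=C(OC/C=C/C(C)C)C1(C)C)C1=CC[C@@H]2C[C@H]1C2(C)C | intermediate
17 | (2R)-5-methoxy-4,6,6-trimethyl-2-[(3S)-4-methylpent-1-en-3-yl]-2-[(1S,5R)-6,6-dimethylbicyclo[3.1.1]hept-2-en-2-yl]cyclohex-4-ene-1,3-dione | COC1=C(C)C(=O)[C@@](C(=O)C1(C)C)([C@@H](C(C)C)C=C)C1=CC[C@@H]2C[C@H]1C2(C)C | intermediate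
18 | B-alkyl-9-borabicyclo[3.3.1]nonane adduct of 17 (boron on the terminal carbon Cd; Ca R, Cb R) | COC1=C(C)C(=O)[C@@](C(=O)C1(C)C)([C@@H](C(C)C)CCB1C2CCCC1CCC2)C1=CC[C@@H]2C[C@H]1C2(C)C | intermediate
19 | (2R)-2-[(3R)-1-hydroxy-4-methylpentan-3-yl]-5-methoxy-4,6,6-trimethyl-2-[(1S,5R)-6,6-dimethylbicyclo[3.1.1]hept-2-en-2-yl]cyclohex-4-ene-1,3-dione | COC1=C(C)C(=O)[C@@](C(=O)C1(C)C)([C@@H](C(C)C)CCO)C1=CC[C@@H]2C[C@H]1C2(C)C | intermediate
20 | (3R)-3-{(1R)-4-methoxy-3,5,5-trimethyl-2,6-dioxo-1-[(1S,5R)-6,6-dimethylbicyclo[3.1.1]hept-2-en-2-yl]cyclohex-3-en-1-yl}-4-methylpentanal | COC1=C(C)C(=O)[C@@](C(=O)C1(C)C)([C@@H](C(C)C)CC=O)C1=CC[C@@H]2C[C@H]1C2(C)C | intermediate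
21 | p-toluenesulfonyl hydrazide | Cc1ccc(cc1)S(=O)(=O)NN | starting material
22 | p-toluenesulfonylhydrazone of aldehyde 20 (Ca R, Cb R) | COC1=C(C)C(=O)[C@@](C(=O)C1(C)C)([C@@H](C(C)C)CC=NNS(=O)(=O)c1ccc(C)cc1)C1=CC[C@@H]2C[C@H]1C2(C)C | intermediate
23 | diazoalkane from 22 (diazo group on Cd) | COC1=C(C)C(=O)[C@@](C(=O)C1(C)C)([C@@H](C(C)C)CC=[N+]=[N-])C1=CC[C@@H]2C[C@H]1C2(C)C | intermediate
24 | 1-pyrazoline: ring B closed by the Cd–Ce bond, N=N bridging Cd and pinane C3, cis-fused on the face anti to the CMe2 bridge | COC1=C(C)C(=O)[C@@]2(C(=O)C1(C)C)[C@@H](C(C)C)C[C@H]3N=N[C@@H]4C[C@@H]5C[C@H]([C@]234)C5(C)C | intermediate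
25 | cyclopropane: 26 with an additional Cd–C3 bond, three-membered ring anti to the CMe2 bridge | COC1=C(C)C(=O)[C@@]2(C(=O)C1(C)C)[C@@H](C(C)C)C[C@H]3[C@@H]4C[C@@H]5C[C@H]([C@]234)C5(C)C | intermediate
26 | target: ring A spiro-fused at Ca (R) to ring B, which carries isopropyl at Cb (R) and is spiro-fused at Ce to the pinane (C1 S, C2 R, C5 R), Ca syn to the CMe2 bridge | COC1=C(C)C(=O)[C@@]2(C(=O)C1(C)C)[C@@H](C(C)C)CC[C@@]21CC[C@@H]2C[C@H]1C2(C)C | target

## Step count and risks

Total number of steps: 15. Longest linear sequence: 12 steps (steps 3 to 7 and 9 to 15, from 5 to 26).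

Step 14 (key step). The diazoalkane may be diverted before it reaches the alkene: loss of nitrogen with a 1,2-hydrogen shift to a terminal alkene, attack on a ring-A carbonyl, or azine formation. The cycloaddition itself may be slow, because Cd must bond to a fully substituted alkene carbon next to quaternary Ca, and irradiation may also excite the ring-A chromophore during nitrogen extrusion. Fallback: a zinc carbenoid in place of the diazoalkane. It sets out from aldehyde 20. Condensation with hydrazine hydrate gives the N-unsubstituted hydrazone F1, iodine and triethylamine convert it into the 1,1-diiodide F2, and diethylzinc in CH2Cl2 then generates the α-iodoalkylzinc carbenoid, which cyclopropanates the pinene alkene intramolecularly (Simmons–Smith) on the same open face. The route is rejoined at 25.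

Step 9. Alkylation may occur at the other carbonyl oxygen (the one beside the methyl-bearing alkene carbon) or at carbon; because the oxygen that carries the allyl group decides Ca in step 10, a wrong regiochemistry would be carried into the wrong Ca configuration. Fallback: intermolecular, catalyst-controlled formation of the Ca–Cb bond. It sets out from 13 and enal 14, which are combined with (R)-α,α-diphenylprolinol trimethylsilyl ether and benzoic acid in toluene at room temperature (iminium-catalysed Michael addition; the catalyst sets Cb, and the Ca epimers are separated). The route is rejoined at aldehyde 20; no new compound is involved.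

Step 10. The facial preference may erode, giving the isomer with both Ca and Cb inverted, or the 1,5-diene product may rearrange further (Cope rearrangement through pinane C3) at the temperature the Claisen step needs. Fallback: metal-catalysed allylation at room temperature. It sets out from 13. Alcohol 15 is converted with methyl chloroformate and pyridine into methyl (2E)-4-methylpent-2-en-1-yl carbonate F3, and 13 is allylated with F3 using [Ir(cod)Cl]2 and a BINOL-derived phosphoramidite ligand; this is a branched-selective allylic alkylation in which the ligand sets Cb. The route is rejoined at 17.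

Step 7. Reductive elimination to the hindered C-alkenyl dione may be slow, leaving O-alkenylation or cleavage of the triflate as the main course. Fallback: a boron-based coupling. It sets out from 12 and 4. PhI(OAc)2 and KOH in methanol convert 12 into the phenyliodonium ylide F4, and Miyaura borylation of 4 (B2pin2, PdCl2(PPh3)2, KOPh) gives the pinenyl boronate F5. Suzuki-type coupling of F4 with F5 (Pd(OAc)2, P(tBu)3, LiOH, aqueous DME) rejoins the route at 13.

Step 15. Reduction of a ring-A carbonyl or of the enol ether may compete, or a bond to Ce may be cleaved instead of Cd–C3. Fallback: a radical ring closure that never forms the cyclopropane. It sets out from tosylhydrazone 22. Fe(acac)3 and PhSiH3 in ethanol at 60 °C transfer a hydrogen atom to pinane C3; the tertiary C2 radical closes ring B 5-exo onto the hydrazone carbon to give the cyclic N′-alkyl sulfonylhydrazide F6, and continued warming expels sulfinate and N2 to leave CH2 at Cd. The route is rejoined at 26. This fallback depends on the radical closing ring B faster than it opens the cyclobutane.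

## Further compounds

F1 | step 14 | N-unsubstituted hydrazone of aldehyde 20 | COC1=C(C)C(=O)[C@@](C(=O)C1(C)C)([C@@H](C(C)C)CC=NN)C1=CC[C@@H]2C[C@H]1C2(C)C
F2 | step 14 | 1,1-diiodide at Cd derived from 20 | COC1=C(C)C(=O)[C@@](C(=O)C1(C)C)([C@@H](C(C)C)CC(I)I)C1=CC[C@@H]2C[C@H]1C2(C)C
F0 | step 9 | none | none
F3 | step 10 | methyl (2E)-4-methylpent-2-en-1-yl carbonate | COC(=O)OC/C=C/C(C)C
F4 | step 7 | phenyliodonium ylide of 12 | COC1=C(C)C(=O)[C-]([I+]c2ccccc2)C(=O)C1(C)C
F5 | step 7 | 2-[(1R,5R)-6,6-dimethylbicyclo[3.1.1]hept-2-en-2-yl]-4,4,5,5-tetramethyl-1,3,2-dioxaborolane | CC1(C)OB(OC1(C)C)C1=CC[C@@H]2C[C@H]1C2(C)C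
F6 | step 15 | cyclised N′-alkyl p-toluenesulfonylhydrazide (26 with NHNHTs on Cd, either configuration at Cd) | COC1=C(C)C(=O)[C@@]2(C(=O)C1(C)C)[C@@H](C(C)C)CC(NNS(=O)(=O)c3ccc(C)cc3)[C@@]21CC[C@@H]2C[C@H]1C2(C)C
A1 | alternative 1 | dimethyl malonate on pinane C2 (Ce) carrying a 4-methylpent-3-enyl chain | COC(=O)C(C(=O)OC)[C@@]1(CCC=C(C)C)CC[C@@H]2C[C@H]1C2(C)C
A2 | alternative 1 | spiro ring-B methyl ester with cis-fused γ-lactone | O=C1OC(C)(C)[C@H]2CC[C@@]3(CC[C@@H]4C[C@H]3C4(C)C)[C@@]12C(=O)OC
A3 | alternative 2 | 2-isobutylidene derivative of dione 12 (either alkene geometry) | COC1=C(C)C(=O)C(=CC(C)C)C(=O)C1(C)C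
A4 | alternative 2 | methyl carbonate of 2-(2-nitroethyl)pin-2-en-4-ol (either configuration at C4) | [O-][N+](=O)CCC1=CC(OC(=O)OC)[C@@H]2C[C@H]1C2(C)C
A5 | alternative 2 | target skeleton with a nitro group on Cc and a pinane C3=C4 alkene | COC1=C(C)C(=O)[C@@]2(C(=O)C1(C)C)[C@@H](C(C)C)C([N+](=O)[O-])C[C@@]21C=C[C@@H]2C[C@H]1C2(C)C
A6 | alternative 3 | ring-B methyl ester (spiro cyclopentane on the pinane, ester on Ca, isopropyl on Cb) | COC(=O)C1[C@@H](C(C)C)CC[C@@]12CC[C@@H]1C[C@H]2C1(C)C
A7 | alternative 3 | 2,2-dimethyl-3-oxopentanoyl chloride | CCC(=O)C(C)(C)C(Cl)=O
A8 | alternative 3 | O-demethyl target, triketone tautomer | O=C1C(C)C(=O)[C@@]2(C(=O)C1(C)C)[C@@H](C(C)C)CC[C@@]21CC[C@@H]2C[C@H]1C2(C)C
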